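## Retrosynthetic overview

- Target 21 ⇐ flavanone 20 by one hydrogenolysis that removes two benzyl ethers and one benzyl carbonate.
- Ring C is closed last by intramolecular Friedel–Crafts acylation (C4–C4a) of the (S)-3-aryloxy-3-arylpropanoic acid 18. The strategy rests on ring A: O1 is para to the piperidine-bearing carbon C6, which is flanked by the C5 and C7 oxygens. The two carbons ortho to the ether oxygen are therefore equivalent, and closure at either gives the 6-substituted chromanone.
- Acid 18 ⇐ Mitsunobu etherification (O1–C2, inversion) of phenol 11 with the (R)-β-hydroxy tert-butyl ester 16, then ester cleavage.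
- Phenol 11 ⇐ 2,4,6-trihydroxybenzaldehyde by sulfinimine formation, 4-chlorobutyl Grignard addition and N-cyclization. Ester 16 ⇐ 4-hydroxybenzaldehyde by Roskamp homologation and asymmetric transfer hydrogenation.
- Ring order: rings A and B are bought, the piperidine ring is formed in step 5, ring C in step 13.

Key step: step 13

Remark: amines are drawn as free bases. In steps 12 and 13 the piperidine nitrogen is present as its trifluoroacetate salt, which keeps it inert. The ring-A oxygen that becomes O1 is carried as an allyl ether so that it can be freed beside the two benzyl ethers.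

## Route

Step 1
Reactants: 1 2,4,6-trihydroxybenzaldehyde
Product: 2 4-(allyloxy)-2,6-dihydroxybenzaldehyde
Conditions: allyl bromide (1.0 equiv), K2CO3 (1.0 equiv), DMF, 0 °C → rt
Reagents that add atoms: allyl bromide C=CCBr
Why: Williamson etherification in which the 4-hydroxyl, para to the formyl group and not hydrogen-bonded to it, is the most acidic and most exposed, so one equivalent of allyl bromide should alkylate it preferentially, with 2-O-allyl and diallyl material removed by chromatography.

Step 2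
Reactants: 2 4-(allyloxy)-2,6-dihydroxybenzaldehyde
Product: 3 4-(allyloxy)-2,6-bis(benzyloxy)benzaldehyde
Conditions: BnBr (2.5 equiv), K2CO3 (3 equiv), DMF, 60 °C
Reagents that add atoms: benzyl bromide BrCc1ccccc1
Why: Williamson etherification of the two remaining hydrogen-bonded phenols needs only excess benzyl bromide and mild heating, and the allyl aryl ether is inert at this temperature (Claisen rearrangement needs far more heat).

Step 3
Reactants: 3 4-(allyloxy)-2,6-bis(benzyloxy)benzaldehyde
Product: 4 (R,E)-N-[4-(allyloxy)-2,6-bis(benzyloxy)benzylidene]-2-methylpropane-2-sulfinamide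
Conditions: (R)-tert-butanesulfinamide (1.2 equiv), Ti(OEt)4 (2.5 equiv), THF, 65 °C
Reagents that add atoms: (R)-2-methylpropane-2-sulfinamide CC(C)(C)[S@@](=O)N
Why: Ellman condensation, in which Ti(OEt)4 acts as Lewis acid and water scavenger to drive the hindered, electron-rich aldehyde to the E-configured N-sulfinyl aldimine without touching the sulfur stereocenter.

Step 4
Reactants: 4 (R,E)-N-[4-(allyloxy)-2,6-bis(benzyloxy)benzylidene]-2-methylpropane-2-sulfinamide; 5 1-bromo-4-chlorobutane
Product: 7 (R)-N-[(1S)-1-[4-(allyloxy)-2,6-bis(benzyloxy)phenyl]-5-chloropentyl]-2-methylpropane-2-sulfinamide, via 4-chlorobutylmagnesium bromide 6 (not isolated)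
Conditions: 5, Mg, Et2O, reflux; then 4, CH2Cl2, −48 °C → rt; sat. aq. NH4Cl
Reagents that add atoms: none
Why: Ellman-type 1,2-addition of a Grignard reagent to an N-tert-butanesulfinyl aldimine, in which magnesium in non-coordinating CH2Cl2 should bind the sulfinyl oxygen in a six-membered chair transition state and deliver the 4-chlorobutyl group to the Si face of the (R)-sulfinyl imine, setting the (S) benzylic carbon, while the C–Cl bond (Mg inserts only into C–Br) is kept for ring closure and the minor diastereomer is removed by chromatography.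

Step 5
Reactants: 7 (R)-N-[(1S)-1-[4-(allyloxy)-2,6-bis(benzyloxy)phenyl]-5-chloropentyl]-2-methylpropane-2-sulfinamide
Product: 8 (2S)-2-[4-(allyloxy)-2,6-bis(benzyloxy)phenyl]-1-[(R)-tert-butylsulfinyl]piperidine
Conditions: NaH, DMF, 0 °C → rt
Reagents that add atoms: none
Why: The sulfinamide anion displaces the primary chloride intramolecularly (6-exo-tet N-alkylation) to form the piperidine ring without affecting the carbon or sulfur stereocenters.

Step 6
Reactants: 8 (2S)-2-[4-(allyloxy)-2,6-bis(benzyloxy)phenyl]-1-[(R)-tert-butylsulfinyl]piperidine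
Product: 10 (2S)-2-[4-(allyloxy)-2,6-bis(benzyloxy)phenyl]-1-methylpiperidine, via secondary amine hydrochloride 9 (not isolated)
Conditions: HCl (4 M in 1,4-dioxane), MeOH, 0 °C; evaporate; then 37% aq. HCHO, NaBH(OAc)3, Et3N, ClCH2CH2Cl, rt
Reagents that add atoms: formaldehyde C=O
Why: Acidic methanolysis cleaves the S–N bond quickly at 0 °C and the freed secondary amine undergoes Borch-type reductive amination with formaldehyde, NaBH(OAc)3 reducing the iminium ion, neither stage touching the C–H bond of the benzylic stereocenter.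

Step 7
Reactants: 10 (2S)-2-[4-(allyloxy)-2,6-bis(benzyloxy)phenyl]-1-methylpiperidine
Product: 11 3,5-bis(benzyloxy)-4-[(2S)-1-methylpiperidin-2-yl]phenol
Conditions: Pd(PPh3)4 (5 mol%), morpholine, THF, rt
Reagents that add atoms: none
Why: Tsuji–Trost deallylation, in which zerovalent palladium ionizes the allyl aryl ether to a π-allyl complex that morpholine intercepts, freeing the phenol under neutral conditions that leave the benzyl ethers, the amine and the stereocenter untouched.

Step 8
Reactants: 12 4-hydroxybenzaldehyde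
Product: 13 benzyl 4-formylphenyl carbonate
Conditions: CbzCl (1.1 equiv), Et3N (1.2 equiv), CH2Cl2, 0 °C
Reagents that add atoms: benzyl chloroformate O=C(Cl)OCc1ccccc1
Why: O-acylation of the phenol by the chloroformate gives the aryl benzyl carbonate, chosen because it withdraws electrons from ring B (suppressing later benzylic ionization) and falls to hydrogenolysis together with the benzyl ethers.

Step 9
Reactants: 13 benzyl 4-formylphenyl carbonate; 14 tert-butyl diazoacetate
Product: 15 tert-butyl 3-{4-[(benzyloxycarbonyl)oxy]phenyl}-3-oxopropanoate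
Conditions: SnCl2 (10 mol%), CH2Cl2, rt
Reagents that add atoms: none
Why: Roskamp homologation, in which SnCl2 activates the aldehyde toward attack by the diazo carbon and a 1,2-hydride shift with loss of N2 gives the β-keto ester directly, the para carbonate keeping the aromatic aldehyde electrophilic enough.

Step 10
Reactants: 15 tert-butyl 3-{4-[(benzyloxycarbonyl)oxy]phenyl}-3-oxopropanoate
Product: 16 tert-butyl (3R)-3-{4-[(benzyloxycarbonyl)oxy]phenyl}-3-hydroxypropanoate
Conditions: RuCl(p-cymene)[(R,R)-TsDPEN] (1 mol%), HCO2H–Et3N (5:2), EtOAc, rt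
Reagents that add atoms: none
Why: Noyori asymmetric transfer hydrogenation of an aryl ketone, in which the (R,R)-TsDPEN ruthenium hydride is expected to give the (R)-carbinol as it does with acetophenone-type ketones, under mildly acidic conditions that spare the carbonate and the tert-butyl ester.

Step 11
Reactants: 11 3,5-bis(benzyloxy)-4-[(2S)-1-methylpiperidin-2-yl]phenol; 16 tert-butyl (3R)-3-{4-[(benzyloxycarbonyl)oxy]phenyl}-3-hydroxypropanoate
Product: 17 tert-butyl (3S)-3-{3,5-bis(benzyloxy)-4-[(2S)-1-methylpiperidin-2-yl]phenoxy}-3-{4-[(benzyloxycarbonyl)oxy]phenyl}propanoate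
Conditions: PPh3, DIAD, toluene, 0 °C → rt
Reagents that add atoms: none
Why: Mitsunobu etherification, in which the phenoxide displaces the alkoxyphosphonium group by SN2 with inversion and so converts the (R)-carbinol into the (S)-aryl ether (the future C2), the electron-poor ring B disfavouring ionization and the cold, non-polar medium limiting elimination to the cinnamate.

Step 12
Reactants: 17 tert-butyl (3S)-3-{3,5-bis(benzyloxy)-4-[(2S)-1-methylpiperidin-2-yl]phenoxy}-3-{4-[(benzyloxycarbonyl)oxy]phenyl}propanoate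
Product: 18 (3S)-3-{3,5-bis(benzyloxy)-4-[(2S)-1-methylpiperidin-2-yl]phenoxy}-3-{4-[(benzyloxycarbonyl)oxy]phenyl}propanoic acid
Conditions: TFA–CH2Cl2 (1:4), Et3SiH (3 equiv), 0 °C → rt; evaporate (product kept as its trifluoroacetate salt)
Reagents that add atoms: none
Why: Acidolysis of the tert-butyl ester through the tert-butyl cation frees the acid while the protonated amine, the benzyl ethers and the carbonate persist, and Et3SiH is included to reduce the tert-butyl cation to isobutane before it can alkylate the phloroglucinol-type ring A.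

Step 13
Reactants: 18 (3S)-3-{3,5-bis(benzyloxy)-4-[(2S)-1-methylpiperidin-2-yl]phenoxy}-3-{4-[(benzyloxycarbonyl)oxy]phenyl}propanoic acid
Product: 20 (2S)-5,7-bis(benzyloxy)-2-{4-[(benzyloxycarbonyl)oxy]phenyl}-6-[(2S)-1-methylpiperidin-2-yl]chroman-4-one, via mixed trifluoroacetic anhydride 19 (not isolated)
Conditions: TFAA (2 equiv), TFA (2 equiv), CH2Cl2, 0 °C; then aq. NaHCO3
Reagents that add atoms: none
Why: TFAA converts the carboxylic acid into the mixed acyl trifluoroacetate 19, whose acylium-like carbon is attacked by the ring A carbon ortho to the ether oxygen (also ortho to one benzyloxy group and para to the other), and loss of a proton from the arenium ion gives the aryl ketone, forming C4–C4a. The closest known reaction type is the intramolecular Friedel–Crafts acylation of 3-aryloxypropanoic acids to chroman-4-ones with TFAA or polyphosphoric acid, here on a phloroglucinol triether that needs no strong Lewis acid. Ring C closes as a six-membered ring by 6-exo-trig attack of the arene carbon on the acyl carbon, the trifluoroacetate leaving group lying outside the ring. No stereocenter is created; C2 is carried unchanged from the Mitsunobu step and the piperidine carbon from the sulfinimine addition. The step needs regioselectivity, secured because O1 is para to the piperidine-bearing carbon so that both ortho carbons give the same 6-substituted chromanone, and it needs the benzylic C2–O1 bond not to ionize, which the electron-withdrawing carbonate on ring B, the low temperature and the absence of a strong Lewis acid are meant to secure. The ammonium nitrogen does not react with TFAA, and the new ketone deactivates ring A against a second acylation or trifluoroacetylation.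

Step 14
Reactants: 20 (2S)-5,7-bis(benzyloxy)-2-{4-[(benzyloxycarbonyl)oxy]phenyl}-6-[(2S)-1-methylpiperidin-2-yl]chroman-4-one
Product: 21 (2S)-5,7-dihydroxy-2-(4-hydroxyphenyl)-6-[(2S)-1-methylpiperidin-2-yl]chroman-4-one
Conditions: H2 (1 atm), 10% Pd/C, EtOAc–MeOH, rt
Reagents that add atoms: none
Why: Hydrogenolysis over Pd/C cleaves the two benzyl aryl ethers and the benzyl carbonate (which then loses CO2) in one neutral operation at room temperature, where the flavanone C2–O1 bond, the ketone and the hindered benzylic C–N bond should react much more slowly, so the reaction is stopped after uptake of three equivalents of H2.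

## Compound list

1 | 2,4,6-trihydroxybenzaldehyde | O=Cc1c(O)cc(O)cc1O | starting material
2 | 4-(allyloxy)-2,6-dihydroxybenzaldehyde | O=Cc1c(O)cc(OCC=C)cc1O | intermediate
3 | 4-(allyloxy)-2,6-bis(benzyloxy)benzaldehyde | O=Cc1c(OCc2ccccc2)cc(OCC=C)cc1OCc1ccccc1 | intermediate
4 | (R,E)-N-[4-(allyloxy)-2,6-bis(benzyloxy)benzylidene]-2-methylpropane-2-sulfinamide | CC(C)(C)[S@@](=O)/N=C/c1c(OCc2ccccc2)cc(OCC=C)cc1OCc1ccccc1 | intermediate
5 | 1-bromo-4-chlorobutane | ClCCCCBr | starting material
6 | 4-chlorobutylmagnesium bromide | ClCCCC[Mg]Br | intermediate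
7 | (R)-N-[(1S)-1-[4-(allyloxy)-2,6-bis(benzyloxy)phenyl]-5-chloropentyl]-2-methylpropane-2-sulfinamide | CC(C)(C)[S@@](=O)N[C@@H](CCCCCl)c1c(OCc2ccccc2)cc(OCC=C)cc1OCc1ccccc1 | intermediate
8 | (2S)-2-[4-(allyloxy)-2,6-bis(benzyloxy)phenyl]-1-[(R)-tert-butylsulfinyl]piperidine | CC(C)(C)[S@@](=O)N1CCCC[C@H]1c1c(OCc2ccccc2)cc(OCC=C)cc1OCc1ccccc1 | intermediate
9 | (2S)-2-[4-(allyloxy)-2,6-bis(benzyloxy)phenyl]piperidine hydrochloride | Cl.N1CCCC[C@H]1c1c(OCc2ccccc2)cc(OCC=C)cc1OCc1ccccc1 | intermediate
10 | (2S)-2-[4-(allyloxy)-2,6-bis(benzyloxy)phenyl]-1-methylpiperidine | CN1CCCC[C@H]1c1c(OCc2ccccc2)cc(OCC=C)cc1OCc1ccccc1 | intermediate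
11 | 3,5-bis(benzyloxy)-4-[(2S)-1-methylpiperidin-2-yl]phenol | CN1CCCC[C@H]1c1c(OCc2ccccc2)cc(O)cc1OCc1ccccc1 | intermediate
12 | 4-hydroxybenzaldehyde | O=Cc1ccc(O)cc1 | starting material
13 | benzyl 4-formylphenyl carbonate | O=Cc1ccc(OC(=O)OCc2ccccc2)cc1 | intermediate
14 | tert-butyl diazoacetate | CC(C)(C)OC(=O)C=[N+]=[N-] | starting material
15 | tert-butyl 3-{4-[(benzyloxycarbonyl)oxy]phenyl}-3-oxopropanoate | CC(C)(C)OC(=O)CC(=O)c1ccc(OC(=O)OCc2ccccc2)cc1 | intermediate
16 | tert-butyl (3R)-3-{4-[(benzyloxycarbonyl)oxy]phenyl}-3-hydroxypropanoate | CC(C)(C)OC(=O)C[C@@H](O)c1ccc(OC(=O)OCc2ccccc2)cc1 | intermediate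
17 | tert-butyl (3S)-3-{3,5-bis(benzyloxy)-4-[(2S)-1-methylpiperidin-2-yl]phenoxy}-3-{4-[(benzyloxycarbonyl)oxy]phenyl}propanoate | CN1CCCC[C@H]1c1c(OCc2ccccc2)cc(O[C@@H](CC(=O)OC(C)(C)C)c2ccc(OC(=O)OCc3ccccc3)cc2)cc1OCc1ccccc1 | intermediate
18 | (3S)-3-{3,5-bis(benzyloxy)-4-[(2S)-1-methylpiperidin-2-yl]phenoxy}-3-{4-[(benzyloxycarbonyl)oxy]phenyl}propanoic acid | CN1CCCC[C@H]1c1c(OCc2ccccc2)cc(O[C@@H](CC(=O)O)c2ccc(OC(=O)OCc3ccccc3)cc2)cc1OCc1ccccc1 | intermediate
19 | (3S)-3-{3,5-bis(benzyloxy)-4-[(2S)-1-methylpiperidin-2-yl]phenoxy}-3-{4-[(benzyloxycarbonyl)oxy]phenyl}propanoic trifluoroacetic anhydride | CN1CCCC[C@H]1c1c(OCc2ccccc2)cc(O[C@@H](CC(=O)OC(=O)C(F)(F)F)c2ccc(OC(=O)OCc3ccccc3)cc2)cc1OCc1ccccc1 | intermediate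
20 | (2S)-5,7-bis(benzyloxy)-2-{4-[(benzyloxycarbonyl)oxy]phenyl}-6-[(2S)-1-methylpiperidin-2-yl]chroman-4-one | CN1CCCC[C@H]1c1c(OCc2ccccc2)cc2c(c1OCc1ccccc1)C(=O)C[C@@H](c1ccc(OC(=O)OCc3ccccc3)cc1)O2 | intermediate
21 | (2S)-5,7-dihydroxy-2-(4-hydroxyphenyl)-6-[(2S)-1-methylpiperidin-2-yl]chroman-4-one | CN1CCCC[C@H]1c1c(O)cc2c(c1O)C(=O)C[C@@H](c1ccc(O)cc1)O2 | target

## Step count and risks

Total step count: 14. Longest linear sequence: 11 steps (steps 1–7 and 11–14, from 2,4,6-trihydroxybenzaldehyde).

**Step 13 (ring closure).** Acid may ionize the benzylic C–O bond next to ring B before acylation occurs. That would erode the configuration at the future C2 or split the acid into a cinnamic acid and phenol 11. Ring A could also be trifluoroacetylated intermolecularly. The fallback closes ring C through O1–C2 instead and sets out from phenol 11. C-acetylation ortho to the hydroxyl (AcOH, TFAA, CH2Cl2, 0 °C; both ortho carbons are equivalent, and any aryl acetate is cleaved in the next basic step) would give 1-{2,4-bis(benzyloxy)-6-hydroxy-3-[(2S)-1-methylpiperidin-2-yl]phenyl}ethan-1-one F1. Claisen–Schmidt condensation with 4-(benzyloxy)benzaldehyde (KOH, EtOH, rt) would give the chalcone (2E)-1-{2,4-bis(benzyloxy)-6-hydroxy-3-[(2S)-1-methylpiperidin-2-yl]phenyl}-3-[4-(benzyloxy)phenyl]prop-2-en-1-one F2, whose single free hydroxyl can close ring C in one direction only. Oxa-Michael cyclization (NaOAc, EtOH, 60 °C) would give (2S)-5,7-bis(benzyloxy)-2-[4-(benzyloxy)phenyl]-6-[(2S)-1-methylpiperidin-2-yl]chroman-4-one F3 together with its (2R)-epimer F4. These are diastereomers and should separate by chromatography, and F4 can be recycled through F2 under the same conditions. Hydrogenolysis of F3 as in step 14 comes back to the route at target 21.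

**Step 11 (Mitsunobu).** The activated carbinol may eliminate to the cinnamate, because the ester α-hydrogens are acidic, or may partly ionize with loss of configuration. The fallback masks the carboxyl carbon as a vinyl group and sets out from aldehyde 13. Brown allylation with (+)-Ipc2B(allyl) (Et2O, −78 °C, non-basic work-up to spare the carbonate) would give benzyl 4-[(1R)-1-hydroxybut-3-en-1-yl]phenyl carbonate F5. Mitsunobu coupling with phenol 11 (PPh3, DIAD) would give, with inversion, benzyl 4-[(1S)-1-{3,5-bis(benzyloxy)-4-[(2S)-1-methylpiperidin-2-yl]phenoxy}but-3-en-1-yl]phenyl carbonate F6. Dihydroxylation (OsO4 cat., N-methylmorpholine N-oxide) would give benzyl 4-[(1S)-1-{3,5-bis(benzyloxy)-4-[(2S)-1-methylpiperidin-2-yl]phenoxy}-3,4-dihydroxybutyl]phenyl carbonate F7. NaIO4 cleavage would give benzyl 4-[(1S)-1-{3,5-bis(benzyloxy)-4-[(2S)-1-methylpiperidin-2-yl]phenoxy}-3-oxopropyl]phenyl carbonate F8. Pinnick oxidation (NaClO2, NaH2PO4, 2-methyl-2-butene) comes back to the route at acid 18.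

**Step 4 (Grignard addition).** Addition to the doubly ortho-substituted, electron-rich aldimine may be slow. Facial selectivity may be low or inverted if magnesium binds the ortho benzyloxy oxygens instead of the sulfinyl oxygen. The fallback builds the piperidine through a cyclic imine and resolves it, setting out from aldehyde 3 and Grignard reagent 6. Addition to the aldehyde would give 1-[4-(allyloxy)-2,6-bis(benzyloxy)phenyl]-5-chloropentan-1-ol F9. Dess–Martin oxidation would give 1-[4-(allyloxy)-2,6-bis(benzyloxy)phenyl]-5-chloropentan-1-one F10. NaN3 (DMF, 60 °C) would give 5-azido-1-[4-(allyloxy)-2,6-bis(benzyloxy)phenyl]pentan-1-one F11. Staudinger/aza-Wittig closure (PPh3, THF, reflux) would give 6-[4-(allyloxy)-2,6-bis(benzyloxy)phenyl]-2,3,4,5-tetrahydropyridine F12. NaBH4 reduction would give racemic 2-[4-(allyloxy)-2,6-bis(benzyloxy)phenyl]piperidine F13, which is resolved by chromatography on a chiral stationary phase. The (S)-enantiomer, as its hydrochloride, comes back to the route at 9 (second stage of step 6).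

Further compounds
F1 | step 13 | 1-{2,4-bis(benzyloxy)-6-hydroxy-3-[(2S)-1-methylpiperidin-2-yl]phenyl}ethan-1-one | CN1CCCC[C@H]1c1c(OCc2ccccc2)cc(O)c(C(C)=O)c1OCc1ccccc1
F2 | step 13 | (2E)-1-{2,4-bis(benzyloxy)-6-hydroxy-3-[(2S)-1-methylpiperidin-2-yl]phenyl}-3-[4-(benzyloxy)phenyl]prop-2-en-1-one | CN1CCCC[C@H]1c1c(OCc2ccccc2)cc(O)c(C(=O)/C=C/c2ccc(OCc3ccccc3)cc2)c1OCc1ccccc1
F3 | step 13 | (2S)-5,7-bis(benzyloxy)-2-[4-(benzyloxy)phenyl]-6-[(2S)-1-methylpiperidin-2-yl]chroman-4-one | CN1CCCC[C@H]1c1c(OCc2ccccc2)cc2c(c1OCc1ccccc1)C(=O)C[C@@H](c1ccc(OCc3ccccc3)cc1)O2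
F4 | step 13 | (2R)-5,7-bis(benzyloxy)-2-[4-(benzyloxy)phenyl]-6-[(2S)-1-methylpiperidin-2-yl]chroman-4-one | CN1CCCC[C@H]1c1c(OCc2ccccc2)cc2c(c1OCc1ccccc1)C(=O)C[C@H](c1ccc(OCc3ccccc3)cc1)O2
F5 | step 11 | benzyl 4-[(1R)-1-hydroxybut-3-en-1-yl]phenyl carbonate | C=CC[C@@H](O)c1ccc(OC(=O)OCc2ccccc2)cc1
F6 | step 11 | benzyl 4-[(1S)-1-{3,5-bis(benzyloxy)-4-[(2S)-1-methylpiperidin-2-yl]phenoxy}but-3-en-1-yl]phenyl carbonate | CN1CCCC[C@H]1c1c(OCc2ccccc2)cc(O[C@@H](CC=C)c2ccc(OC(=O)OCc3ccccc3)cc2)cc1OCc1ccccc1
F7 | step 11 | benzyl 4-[(1S)-1-{3,5-bis(benzyloxy)-4-[(2S)-1-methylpiperidin-2-yl]phenoxy}-3,4-dihydroxybutyl]phenyl carbonate | CN1CCCC[C@H]1c1c(OCc2ccccc2)cc(O[C@@H](CC(O)CO)c2ccc(OC(=O)OCc3ccccc3)cc2)cc1OCc1ccccc1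
F8 | step 11 | benzyl 4-[(1S)-1-{3,5-bis(benzyloxy)-4-[(2S)-1-methylpiperidin-2-yl]phenoxy}-3-oxopropyl]phenyl carbonate | CN1CCCC[C@H]1c1c(OCc2ccccc2)cc(O[C@@H](CC=O)c2ccc(OC(=O)OCc3ccccc3)cc2)cc1OCc1ccccc1
F9 | step 4 | 1-[4-(allyloxy)-2,6-bis(benzyloxy)phenyl]-5-chloropentan-1-ol (racemic) | OC(CCCCCl)c1c(OCc2ccccc2)cc(OCC=C)cc1OCc1ccccc1
F10 | step 4 | 1-[4-(allyloxy)-2,6-bis(benzyloxy)phenyl]-5-chloropentan-1-one | O=C(CCCCCl)c1c(OCc2ccccc2)cc(OCC=C)cc1OCc1ccccc1
F11 | step 4 | 5-azido-1-[4-(allyloxy)-2,6-bis(benzyloxy)phenyl]pentan-1-one | O=C(CCCCN=[N+]=[N-])c1c(OCc2ccccc2)cc(OCC=C)cc1OCc1ccccc1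
F12 | step 4 | 6-[4-(allyloxy)-2,6-bis(benzyloxy)phenyl]-2,3,4,5-tetrahydropyridine | C1CCN=C(C1)c1c(OCc2ccccc2)cc(OCC=C)cc1OCc1ccccc1
F13 | step 4 | 2-[4-(allyloxy)-2,6-bis(benzyloxy)phenyl]piperidine (racemic) | N1CCCCC1c1c(OCc2ccccc2)cc(OCC=C)cc1OCc1ccccc1
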